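The route rests on cutting the O1–C2 bond of the dioxane ring (2,3-dihydro-1,4-benzodioxine numbering: C2 carries methyl, C3 the trimethoxyphenyl group, C6 allyl). The feature exploited is the methyl group on C2 next to O1, which is the Markovnikov trace of a phenol O–H added across a vinyl group. One cobalt-catalysed hydrogen-atom-transfer/radical-polar crossover hydroalkoxylation therefore closes the dioxane ring, creates the methyl group and sets C2 trans to C3. Its precursor is an open-chain phenol, the (S)-1-arylallyl monoether of 4-bromocatechol. The stereocentre of that ether comes from an iridium-catalysed asymmetric allylic etherification. Bromine stands in for the competing allyl alkene and is exchanged last.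

Key step: step 5

Assumption: the (Sa,Sc,Sc) antipode of the binaphthol-derived bis(1-phenylethyl)phosphoramidite is taken to direct the aryloxide to the allyl face that gives the (S)-ether. If the sense proves opposite, the mirror-image ligand is used and nothing else changes.

Step 1
Reactants: 1 methyl (E)-3-(3,4,5-trimethoxyphenyl)prop-2-enoate
Product: 2 (E)-3-(3,4,5-trimethoxyphenyl)prop-2-en-1-ol
Conditions: iBu2AlH (2.2 equiv), CH2Cl2, −78 °C to 0 °C; aq. potassium sodium tartrate
Reagents that add atoms: none
Why: Ester reduction with iBu2AlH takes the conjugated ester in 1,2-fashion to the allylic alcohol and leaves the E alkene and the aryl methyl ethers untouched.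

Step 2
Reactants: 2 (E)-3-(3,4,5-trimethoxyphenyl)prop-2-en-1-ol
Product: 3 methyl (E)-3-(3,4,5-trimethoxyphenyl)prop-2-en-1-yl carbonate
Conditions: ClCO2Me (1.3 equiv), pyridine (2 equiv), CH2Cl2, 0 °C
Reagents that add atoms: methyl chloroformate, COC(=O)Cl
Why: O-Acylation of the primary allylic alcohol with a chloroformate gives the linear carbonate, the standard leaving group for iridium allyl chemistry.

Step 3
Reactants: 3 methyl (E)-3-(3,4,5-trimethoxyphenyl)prop-2-en-1-yl carbonate; 4 4-bromo-2-hydroxybenzaldehyde
Product: 6 4-bromo-2-{[(1S)-1-(3,4,5-trimethoxyphenyl)prop-2-en-1-yl]oxy}benzaldehyde, via lithium 5-bromo-2-formylphenolate 5 (not isolated)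
Conditions: 4 (2 equiv), LiOtBu (2 equiv), THF, rt; then 3, [Ir(cod)Cl]2 (2 mol%), (Sa,Sc,Sc)-(1,1'-binaphthalene-2,2'-diyl) N,N-bis(1-phenylethyl)phosphoramidite (4 mol%, catalyst pre-activated with nPrNH2 and freed of volatiles), THF, rt
Reagents that add atoms: lithium tert-butoxide, [Li+].CC(C)(C)[O-] (lithium of 5 only)
Why: In this iridium-catalysed asymmetric allylic etherification the cyclometallated iridium phosphoramidite ionises the linear carbonate to an allyl complex, the aryloxide attacks the aryl-substituted terminus to give the branched ether, and the ligand sets the new C–O stereocentre as S.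

Step 4
Reactants: 6 4-bromo-2-{[(1S)-1-(3,4,5-trimethoxyphenyl)prop-2-en-1-yl]oxy}benzaldehyde
Product: 8 4-bromo-2-{[(1S)-1-(3,4,5-trimethoxyphenyl)prop-2-en-1-yl]oxy}phenol, via aryl formate 7 (not isolated)
Conditions: mCPBA (1.2 equiv), CH2Cl2, 0 °C to rt, aq. NaHCO3 wash; crude 7, K2CO3 (cat.), MeOH, 0 °C
Reagents that add atoms: mCPBA, O=C(OO)c1cccc(Cl)c1
Why: In this Baeyer–Villiger oxidation the ortho-alkoxyaryl group should migrate in the Criegee adduct faster than hydride, and faster than the peracid epoxidises the electron-poor monosubstituted alkene, and mild methanolysis of formate 7 then frees the phenol without touching the stereocentre.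

Step 5
Reactants: 8 4-bromo-2-{[(1S)-1-(3,4,5-trimethoxyphenyl)prop-2-en-1-yl]oxy}phenol
Product: 9 (2R,3R)-6-bromo-2-methyl-3-(3,4,5-trimethoxyphenyl)-2,3-dihydro-1,4-benzodioxine
Conditions: [N,N'-bis(3,5-di-tert-butylsalicylidene)-2,3-dimethylbutane-2,3-diaminato]cobalt (divalent cobalt, 5 mol%), N-fluoro-2,4,6-trimethylpyridinium triflate (1.5 equiv), (Me2SiH)2O (1.5 equiv), PhCF3, argon, 0 °C to rt
Reagents that add atoms: none
Why: The N-fluoropyridinium salt oxidises the divalent cobalt complex to trivalent cobalt, the silane converts this into a cobalt hydride, hydrogen-atom transfer to the terminal CH2 of the vinyl group gives the secondary C2 radical, cobalt captures it, one-electron oxidation gives a cationic tetravalent alkylcobalt species, and the neighbouring phenol oxygen displaces cobalt from C2 while collidine takes up the proton. The closest known reaction type is the cobalt-salen hydrogen-atom-transfer/radical-polar crossover hydroalkoxylation (a Mukaiyama-type hydrofunctionalisation) of alkenyl alcohols and alkenyl phenols to saturated oxygen heterocycles. The only ring closed is the dioxane ring, 6-exo with respect to the alkene and 6-exo-tet at the alkylcobalt stage; a 7-endo closure is excluded because hydrogen is delivered to the terminal carbon only. The new stereocentre C2 is controlled by the C3 stereocentre: the two epimeric alkylcobalt species interconvert by Co–C homolysis (Curtin–Hammett situation) and the faster displacement runs through the half-chair in which the C3 aryl group and the nascent C2 methyl group are anti and the bulky cobalt leaving group points away from the aryl group, which leads to the trans (2R,3R) isomer, also the more stable one. The step needs Markovnikov regioselectivity, secured by the monosubstituted alkene, and chemoselectivity, secured because 8 holds a single alkene (bromine keeps the place of the allyl group) and the aryl bromide and aryl ethers are inert under these nearly neutral conditions. Capture of the radical by cobalt and the short tether should outrun loss of the aryloxyl group from C3 and hydrogen back-transfer, which is why a generous catalyst loading and low temperature are chosen.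

Step 6
Reactants: 9 (2R,3R)-6-bromo-2-methyl-3-(3,4,5-trimethoxyphenyl)-2,3-dihydro-1,4-benzodioxine
Product: 10 (2R,3R)-2-methyl-6-(prop-2-en-1-yl)-3-(3,4,5-trimethoxyphenyl)-2,3-dihydro-1,4-benzodioxine
Conditions: allylSnBu3 (1.5 equiv), Pd(PPh3)4 (5 mol%), toluene, 110 °C
Reagents that add atoms: allyltributylstannane, C=CC[Sn](CCCC)(CCCC)CCCC
Why: In this Stille coupling zerovalent palladium inserts into the aryl C–Br bond, the allyl group is transferred from tin and reductive elimination forms the aryl–allyl bond, with neither stereocentre of the dioxane ring involved.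

Compound list
1 | methyl (E)-3-(3,4,5-trimethoxyphenyl)prop-2-enoate | COC(=O)/C=C/c1cc(OC)c(OC)c(OC)c1 | starting material
2 | (E)-3-(3,4,5-trimethoxyphenyl)prop-2-en-1-ol | OC/C=C/c1cc(OC)c(OC)c(OC)c1 | intermediate
3 | methyl (E)-3-(3,4,5-trimethoxyphenyl)prop-2-en-1-yl carbonate | COC(=O)OC/C=C/c1cc(OC)c(OC)c(OC)c1 | intermediate
4 | 4-bromo-2-hydroxybenzaldehyde | O=Cc1ccc(Br)cc1O | starting material
5 | lithium 5-bromo-2-formylphenolate (not isolated) | [Li+].[O-]c1cc(Br)ccc1C=O | intermediate
6 | 4-bromo-2-{[(1S)-1-(3,4,5-trimethoxyphenyl)prop-2-en-1-yl]oxy}benzaldehyde | O=Cc1ccc(Br)cc1O[C@H](c1cc(OC)c(OC)c(OC)c1)C=C | intermediate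
7 | 4-bromo-2-{[(1S)-1-(3,4,5-trimethoxyphenyl)prop-2-en-1-yl]oxy}phenyl formate (not isolated) | O=COc1ccc(Br)cc1O[C@H](c1cc(OC)c(OC)c(OC)c1)C=C | intermediate
8 | 4-bromo-2-{[(1S)-1-(3,4,5-trimethoxyphenyl)prop-2-en-1-yl]oxy}phenol | Oc1ccc(Br)cc1O[C@H](c1cc(OC)c(OC)c(OC)c1)C=C | intermediate
9 | (2R,3R)-6-bromo-2-methyl-3-(3,4,5-trimethoxyphenyl)-2,3-dihydro-1,4-benzodioxine | Brc1ccc2c(c1)O[C@H](c1cc(OC)c(OC)c(OC)c1)[C@@H](C)O2 | intermediate
10 | (2R,3R)-2-methyl-6-(prop-2-en-1-yl)-3-(3,4,5-trimethoxyphenyl)-2,3-dihydro-1,4-benzodioxine | C=CCc1ccc2c(c1)O[C@H](c1cc(OC)c(OC)c(OC)c1)[C@@H](C)O2 | target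

Total step count: 6. Longest linear sequence: 6 (1 → 2 → 3 → 6 → 8 → 9 → 10).

Steps most likely to fail

Step 5.
- **Possible failures:** The C2 radical may fragment with expulsion of the aryloxyl group from C3. Hydrogen back-transfer from C3 may move the double bond into conjugation and erase the stereocentre. A hydride or aryl shift may intervene at the cationic stage. The free phenol may be oxidised by the N–F salt. The trans/cis discrimination may be weak.
- **Fallback (from 8, back at 9):** The radical hydrofunctionalisation is replaced by a polar halocyclisation followed by a separate reduction. I2 and NaHCO3 in MeCN at 0 °C should close the same O1–C2 bond through the iodonium ion (6-exo) to give (2S,3R)-6-bromo-2-(iodomethyl)-3-(3,4,5-trimethoxyphenyl)-2,3-dihydro-1,4-benzodioxine F1. LiEt3BH in THF at 0 °C should then replace the primary iodide by hydride in an SN2 reaction and give 9 with the aryl bromide intact.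

Step 3.
- **Possible failures:** The chelated, electron-poor aryloxide may attack sluggishly. The catalyst may re-ionise the branched ether, with drift to the linear isomer and erosion of enantiopurity.
- **Fallback (from 2, back at 6):** The aryl–oxygen bond is made instead of the allyl–oxygen bond.
  - Sharpless asymmetric epoxidation of 2 (Ti(OiPr)4, D-(−)-diisopropyl tartrate, tBuOOH, 4 Å sieves, CH2Cl2, −20 °C) should give [(2R,3R)-3-(3,4,5-trimethoxyphenyl)oxiran-2-yl]methanol F2.
  - Appel-type iodination (PPh3, I2, imidazole) should give (2S,3R)-2-(iodomethyl)-3-(3,4,5-trimethoxyphenyl)oxirane F3.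
  - Reductive opening with zinc dust in EtOH should give (1S)-1-(3,4,5-trimethoxyphenyl)prop-2-en-1-ol F4.
  - SNAr reaction of F4 with 4-bromo-2-fluorobenzaldehyde (NaH, THF/DMF, 0 °C) leaves the carbinol C–O bond untouched and should deliver 6.

Step 4.
- **Possible failures:** The vinyl group may be epoxidised in competition. Hydride may migrate instead of aryl, which gives over-oxidation to the acid level. The acid formed may promote ionisation of the allylic benzylic ether.
- **Fallback (from 3, back at 8):** The formyl group is dispensed with altogether. Compound 3 is coupled under the iridium catalysis of step 3 with excess catechol (symmetrical, so no regiochemical question) and K3PO4 to give 2-{[(1S)-1-(3,4,5-trimethoxyphenyl)prop-2-en-1-yl]oxy}phenol F5. The free hydroxyl group then directs bromination with Bu4NBr3 (CH2Cl2/MeOH, 0 °C) to its para position, which gives 8.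

Further compounds
F1 | step 5 | (2S,3R)-6-bromo-2-(iodomethyl)-3-(3,4,5-trimethoxyphenyl)-2,3-dihydro-1,4-benzodioxine | Brc1ccc2c(c1)O[C@H](c1cc(OC)c(OC)c(OC)c1)[C@@H](CI)O2
F2 | step 3 | [(2R,3R)-3-(3,4,5-trimethoxyphenyl)oxiran-2-yl]methanol | O1[C@H](c2cc(OC)c(OC)c(OC)c2)[C@H]1CO
F3 | step 3 | (2S,3R)-2-(iodomethyl)-3-(3,4,5-trimethoxyphenyl)oxirane | O1[C@H](c2cc(OC)c(OC)c(OC)c2)[C@H]1CI
F4 | step 3 | (1S)-1-(3,4,5-trimethoxyphenyl)prop-2-en-1-ol | O[C@H](c1cc(OC)c(OC)c(OC)c1)C=C
F5 | step 4 | 2-{[(1S)-1-(3,4,5-trimethoxyphenyl)prop-2-en-1-yl]oxy}phenol | Oc1ccccc1O[C@H](c1cc(OC)c(OC)c(OC)c1)C=C
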